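**Retrosynthetic overview**
- Final operations: O‑MOM removal and C2 protodesilylation of a 2‑silyl isoflavone.
- Key disconnection: the pyranone ring (C3–C4 and O1–C2) is formed last by Rh(III)-catalysed formyl C–H activation/annulation of an A‑ring salicylaldehyde with a B‑ring aryl(silyl)alkyne.
- A‑ring fragment: resorcinol → C2 prenylation by directed metalation → Ir C–H borylation/oxidation at C5 → ortho‑formylation of the resulting C2v‑symmetric phenol, which fixes the 6‑prenyl (not 8‑prenyl) pattern.
- B‑ring fragment: resorcinol + 3,3‑dimethylacrylic acid → 7‑hydroxy‑2,2‑dimethylchromanone → C6 bromination → chromene → Sonogashira.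
- Ring order: B‑ring pyran (step 6, unsaturated in step 10), then the central pyranone (step 12).

Assumption: the target has no stereocentres and no stereogenic double bonds, so it is a single achiral compound and no stereocontrol is required.

**Branch A (A‑ring salicylaldehyde)**

Step 1
Reactants: 1 resorcinol
Product: 2 1,3‑bis(methoxymethoxy)benzene
Conditions: MOMCl, i‑Pr2NEt, CH2Cl2, 0 °C→rt
Reagents that add atoms: chloromethyl methyl ether, COCCl
Why: Standard phenol O‑alkylation (MOM protection); the MOM groups also serve as ortho‑directing groups for step 2.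

Step 2
Reactants: 2 1,3‑bis(methoxymethoxy)benzene; 3 prenyl bromide (1‑bromo‑3‑methylbut‑2‑ene)
Product: 4 1,3‑bis(methoxymethoxy)‑2‑(3‑methylbut‑2‑en‑1‑yl)benzene
Conditions: n‑BuLi, TMEDA, THF, 0 °C→rt; then CuBr·SMe2, 3, −78 °C→rt
Reagents that add atoms: none beyond reactant 3
Why: Directed ortho‑metalation occurs at C2 between the two OMOM groups, and the aryl copper species is alkylated by prenyl bromide at the primary (SN2) terminus.

Step 3
Reactants: 4
Product: 5 2‑[3,5‑bis(methoxymethoxy)‑4‑(3‑methylbut‑2‑en‑1‑yl)phenyl]‑4,4,5,5‑tetramethyl‑1,3,2‑dioxaborolane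
Conditions: [Ir(OMe)(cod)]2 (1.5 mol%), dtbpy (3 mol%), B2pin2 (0.7 equiv), THF, 65 °C
Reagents that add atoms: bis(pinacolato)diboron, CC1(C)OB(OC1(C)C)B1OC(C)(C)C(C)(C)O1
Why: Sterically controlled Ir‑catalysed aromatic C–H borylation takes the only ring C–H not flanked by a substituent (C5, meta to both OMOM groups); the hindered trisubstituted prenyl alkene is much less reactive.

Step 4
Reactants: 5
Product: 6 3,5‑bis(methoxymethoxy)‑4‑(3‑methylbut‑2‑en‑1‑yl)phenol
Conditions: NaBO3·4H2O, THF/H2O, rt
Reagents that add atoms: sodium perborate (source of the hydroxyl O), [Na+].[Na+].O[B-]1(O)OO[B-](O)(O)OO1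
Why: Mild nucleophilic oxidation of the aryl–B bond (boron‑to‑oxygen 1,2‑shift) gives the phenol without touching the unactivated alkene or the MOM ethers.

Step 5
Reactants: 6; 7 paraformaldehyde
Product: 8 6‑hydroxy‑2,4‑bis(methoxymethoxy)‑3‑(3‑methylbut‑2‑en‑1‑yl)benzaldehyde (CHO flanked by OH and OMOM; prenyl between the two OMOM groups)
Conditions: MgCl2, Et3N, (CH2O)n, MeCN, reflux
Reagents that add atoms: none beyond reactant 7
Why: Magnesium phenoxide‑mediated ortho‑formylation (Casnati–Skattebøl) is exclusively ortho and non‑acidic; the two ortho positions of 6 are equivalent by symmetry, so one regioisomer forms.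

**Branch B (B‑ring alkyne)**

Step 6
Reactants: 1 resorcinol; 9 3,3‑dimethylacrylic acid
Product: 10 7‑hydroxy‑2,2‑dimethylchroman‑4‑one
Conditions: MsOH/P2O5 (Eaton's reagent), 70 °C
Reagents that add atoms: none beyond reactant 9
Why: Friedel–Crafts acylation at C4 of resorcinol followed by intramolecular oxa‑Michael addition of the ortho OH gives the 7‑hydroxychromanone, fixing the linear ring fusion.

Step 7
Reactants: 10
Product: 11 7‑(methoxymethoxy)‑2,2‑dimethylchroman‑4‑one
Conditions: MOMCl, i‑Pr2NEt, CH2Cl2, 0 °C→rt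
Reagents that add atoms: chloromethyl methyl ether, COCCl
Why: Standard MOM protection of the acidic para‑acyl phenol.

Step 8
Reactants: 11
Product: 12 6‑bromo‑7‑(methoxymethoxy)‑2,2‑dimethylchroman‑4‑one
Conditions: NBS, MeCN, 0 °C→rt
Reagents that add atoms: N‑bromosuccinimide, O=C1CCC(=O)N1Br
Why: Electrophilic aromatic bromination goes to C6 (ortho to OMOM, para to the ring oxygen) in preference to the doubly flanked C8, as for 2,4‑dialkoxyacetophenones; it is done before the electron‑rich chromene alkene exists.

Step 9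
Reactants: 12
Product: 13 6‑bromo‑7‑(methoxymethoxy)‑2,2‑dimethylchroman‑4‑ol (racemic; the carbinol centre is removed in step 10)
Conditions: NaBH4, MeOH/THF, 0 °C→rt
Reagents that add atoms: none
Why: Simple hydride reduction of the aryl ketone; the aryl bromide and MOM ether are inert.

Step 10
Reactants: 13
Product: 14 6‑bromo‑7‑(methoxymethoxy)‑2,2‑dimethyl‑2H‑chromene
Conditions: MsCl, Et3N, DMAP (cat.), CH2Cl2, 0 °C→rt
Reagents that add atoms: none
Why: The benzylic mesylate, activated by the para OMOM and ortho ring oxygen, eliminates in situ (E1/E2 dehydration) to the chromene under non‑acidic conditions that keep the MOM ether.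

Step 11
Reactants: 14; 15 trimethylsilylacetylene
Product: 16 trimethyl{[7‑(methoxymethoxy)‑2,2‑dimethyl‑2H‑chromen‑6‑yl]ethynyl}silane
Conditions: Pd(PhCN)2Cl2 (3 mol%), P(t‑Bu)3·HBF4 (6 mol%), CuI (2 mol%), i‑Pr2NH, dioxane, rt→50 °C
Reagents that add atoms: none beyond reactant 15
Why: Sonogashira coupling; the bulky electron‑rich phosphine allows oxidative addition of the electron‑rich aryl bromide under mild conditions that leave the chromene alkene and C–Si bond intact.

**Fragment union and end‑game**

Step 12
Reactants: 8 (salicylaldehyde); 16 (aryl silyl alkyne)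
Product: 17 5,7‑bis(methoxymethoxy)‑3‑[7‑(methoxymethoxy)‑2,2‑dimethyl‑2H‑chromen‑6‑yl]‑6‑(3‑methylbut‑2‑en‑1‑yl)‑2‑(trimethylsilyl)‑4H‑chromen‑4‑one
Conditions: [Cp*RhCl2]2 (2.5 mol%), Cu(OAc)2 (2.2 equiv), NaOAc (0.3 equiv), o‑xylene, 110 °C, N2
Reagents that add atoms: none
Why: Proposed new method: Rh(III)-catalysed oxidative formyl C–H activation/[4+2] annulation of a salicylaldehyde with an aryl(trimethylsilyl)acetylene, using silicon as a traceless regiocontrol element to give the 3‑aryl (isoflavone) rather than 2‑aryl (flavone) chromone. Phenoxide‑directed C–H rhodation gives a five‑membered acyl rhodacycle; the alkyne inserts with Rh on the silyl‑bearing carbon (α‑silyl stabilisation of C–Rh, and the o,p‑dioxygenated aryl polarises the alkyne so the aryl‑bearing carbon accepts the migrating acyl); C–O reductive elimination closes the pyranone and Cu(II) reoxidises Rh(I). Closest known reactions: Rh‑catalysed oxidative coupling of salicylaldehydes with internal alkynes to 2,3‑disubstituted chromones, and silyl‑directed regiocontrol in Larock‑type heteroannulation.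

Step 13
Reactants: 17
Product: 18 5,7‑bis(methoxymethoxy)‑3‑[7‑(methoxymethoxy)‑2,2‑dimethyl‑2H‑chromen‑6‑yl]‑6‑(3‑methylbut‑2‑en‑1‑yl)‑4H‑chromen‑4‑one
Conditions: TBAF, AcOH (1:1), THF, 0 °C→rt
Reagents that add atoms: none
Why: Fluoride‑induced protodesilylation of the oxygen‑substituted vinylsilane (as for 2‑silyl benzofurans and indoles); the acetic acid buffer protects the chromone from base‑induced ring opening.

Step 14
Reactants: 18
Product: 19 Krausianone 2, 5,7‑dihydroxy‑3‑(7‑hydroxy‑2,2‑dimethyl‑2H‑chromen‑6‑yl)‑6‑(3‑methylbut‑2‑en‑1‑yl)‑4H‑chromen‑4‑one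
Conditions: TMSOTf, 2,2′‑bipyridyl, MeCN, 0 °C→rt; then H2O
Reagents that add atoms: none
Why: Mild cleavage of aryl MOM ethers via aryl silyl ethers and aqueous hydrolysis; it avoids the protic acid that would cyclise the prenyl group onto the adjacent phenols or add to the chromene.

**Compound list**
1 | resorcinol | Oc1cccc(O)c1 | starting material
2 | 1,3‑bis(methoxymethoxy)benzene | COCOc1cccc(OCOC)c1 | intermediate
3 | prenyl bromide (1‑bromo‑3‑methylbut‑2‑ene) | CC(C)=CCBr | starting material
4 | 1,3‑bis(methoxymethoxy)‑2‑(3‑methylbut‑2‑en‑1‑yl)benzene | COCOc1cccc(OCOC)c1CC=C(C)C | intermediate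
5 | 2‑[3,5‑bis(methoxymethoxy)‑4‑prenylphenyl]‑4,4,5,5‑tetramethyl‑1,3,2‑dioxaborolane | COCOc1cc(B2OC(C)(C)C(C)(C)O2)cc(OCOC)c1CC=C(C)C | intermediate
6 | 3,5‑bis(methoxymethoxy)‑4‑(3‑methylbut‑2‑en‑1‑yl)phenol | COCOc1cc(O)cc(OCOC)c1CC=C(C)C | intermediate
7 | paraformaldehyde (as formaldehyde) | C=O | starting material
8 | 6‑hydroxy‑2,4‑bis(methoxymethoxy)‑3‑(3‑methylbut‑2‑en‑1‑yl)benzaldehyde | COCOc1cc(O)c(C=O)c(OCOC)c1CC=C(C)C | intermediate
9 | 3,3‑dimethylacrylic acid | CC(C)=CC(=O)O | starting material
10 | 7‑hydroxy‑2,2‑dimethylchroman‑4‑one | CC1(C)CC(=O)c2ccc(O)cc2O1 | intermediate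
11 | 7‑(methoxymethoxy)‑2,2‑dimethylchroman‑4‑one | COCOc1ccc2c(c1)OC(C)(C)CC2=O | intermediate
12 | 6‑bromo‑7‑(methoxymethoxy)‑2,2‑dimethylchroman‑4‑one | COCOc1cc2c(cc1Br)C(=O)CC(C)(C)O2 | intermediate
13 | 6‑bromo‑7‑(methoxymethoxy)‑2,2‑dimethylchroman‑4‑ol (racemic) | COCOc1cc2c(cc1Br)C(O)CC(C)(C)O2 | intermediate
14 | 6‑bromo‑7‑(methoxymethoxy)‑2,2‑dimethyl‑2H‑chromene | COCOc1cc2c(cc1Br)C=CC(C)(C)O2 | intermediate
15 | trimethylsilylacetylene | C#C[Si](C)(C)C | starting material
16 | trimethyl{[7‑(methoxymethoxy)‑2,2‑dimethyl‑2H‑chromen‑6‑yl]ethynyl}silane | COCOc1cc2c(cc1C#C[Si](C)(C)C)C=CC(C)(C)O2 | intermediate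
17 | 2‑(trimethylsilyl) tris‑MOM isoflavone (see step 12) | COCOc1cc2oc([Si](C)(C)C)c(-c3cc4c(cc3OCOC)OC(C)(C)C=C4)c(=O)c2c(OCOC)c1CC=C(C)C | intermediate
18 | tris‑MOM Krausianone 2 (see step 13) | COCOc1cc2occ(-c3cc4c(cc3OCOC)OC(C)(C)C=C4)c(=O)c2c(OCOC)c1CC=C(C)C | intermediate
19 | Krausianone 2 | CC(C)=CCc1c(O)cc2occ(-c3cc4c(cc3O)OC(C)(C)C=C4)c(=O)c2c1O | target

**Totals**
Total steps: 14 (branch A: steps 1–5; branch B: steps 6–11; union and end‑game: steps 12–14).
Longest linear sequence: 9 steps (steps 6–14).

**Three steps most likely to fail, with fallbacks**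
1. Step 12 (proposed new Rh annulation). Risks: wrong insertion regiochemistry, slow insertion of the hindered silylalkyne, or decarbonylation. Fallback (known chemistry): convert 8 to the 2‑hydroxyacetophenone (MeMgBr, then MnO2), make the enaminone with DMF‑DMA and cyclise with I2 to the 3‑iodochromone; convert 14 to its pinacol boronate (n‑BuLi, i‑PrOBpin); join by Suzuki–Miyaura coupling (Pd(dppf)Cl2, aq. K2CO3, dioxane) to give 18 directly.
2. Step 3 (Ir borylation in the presence of the prenyl alkene). Risks: alkene hydroboration, reduction or isomerisation. Fallback: change the order. Borylate/oxidise 2 (no alkene present) to 3,5‑bis(methoxymethoxy)phenol, protect as the TIPS ether, lithiate between the two OMOM groups, prenylate via the cuprate, and remove TIPS with TBAF to reach 6.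
3. Step 14 (global MOM removal next to a prenyl/phenol pair and a chromene). Risks: chroman formation by prenyl cyclisation, or addition to the chromene. Fallback: change the protecting‑group strategy to SEM ethers throughout (same directed metalation, borylation and annulation chemistry), so the end‑game is fluoride only and removes the C2 silyl group and all three O‑protecting groups without any acid.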